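**Retrosynthetic overview**
1. The last C–C bond is C3(ring A)–CHO. The formyl carbon arrives as a nucleophile: the nitronate of nitromethane (a formyl anion equivalent) is coupled under Pd catalysis to the electrophilic C3–I carbon of the complete, unprotected depside 7, and unmasked by a Nef reaction in the same flask.
2. Because the ring A formyl group arrives last, the ring B carboxyl can be carried as an aldehyde and oxidised (Pinnick), so no protecting group is needed.
3. The depside C–O bond comes from trifluoroacetic anhydride condensation of iodo acid 4 with phenolic aldehyde 5.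
4. Acid 4 comes from methyl orsellinate 1 by iodination at C3 (between the two hydroxyls), 4-O-methylation and saponification.
5. No ring is built: ring A (from 1) and ring B (from 5) are bought as arenes.

Assumption: the target has no stereocentre and no stereogenic axis (its SMILES carries no stereo descriptor), so it is one achiral compound and no step has to control configuration.

**Step 1**
Reactants: 1 methyl orsellinate (methyl 2,4-dihydroxy-6-methylbenzoate)
Product: 2 methyl 2,4-dihydroxy-3-iodo-6-methylbenzoate
Conditions: I2 (1.0 equiv), NaHCO3 (1.1 equiv), THF–H2O 1:1, 0 °C, 1 h; aq. Na2S2O3 work-up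
Reagents that add atoms: iodine, [I][I]
Why: In aqueous NaHCO3 the non-chelated 4-OH is ionised and electrophilic aromatic iodination of the phenoxide goes to C3, the carbon flanked by both oxygens (the selectivity that gives 2-iodoresorcinol from resorcinol), while C5 is shielded by the 6-methyl group; no stereocentre is created.

**Step 2**
Reactants: 2 methyl 2,4-dihydroxy-3-iodo-6-methylbenzoate
Product: 4 2-hydroxy-3-iodo-4-methoxy-6-methylbenzoic acid, via methyl 3-iodoeverninate 3 (not isolated)
Conditions: MeI (1.1 equiv), K2CO3 (1.5 equiv), acetone, 40 °C; acetone distilled off; then KOH (6 equiv), DMSO–H2O 4:1, 80 °C; then 2 M HCl, 0 °C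
Reagents that add atoms: iodomethane, CI; potassium hydroxide, [K+].[OH-]
Why: K2CO3 ionises only the free 4-OH (the 2-OH is hydrogen-bonded to the ester), so the Williamson methylation is selective, and KOH in aqueous DMSO then saponifies the hindered ester (BAc2) without touching the aryl iodide; no stereocentre is created.

**Step 3**
Reactants: 4 2-hydroxy-3-iodo-4-methoxy-6-methylbenzoic acid; 5 2,4-dihydroxy-3,6-dimethylbenzaldehyde
Product: 6 4-formyl-3-hydroxy-2,5-dimethylphenyl 2-hydroxy-3-iodo-4-methoxy-6-methylbenzoate
Conditions: (CF3CO)2O (6 equiv), toluene, 20 °C, 4 h; then H2O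
Reagents that add atoms: none
Why: Trifluoroacetic anhydride turns the electron-rich, di-ortho-substituted acid into a mixed anhydride (acylium-like) that acylates the only non-chelated hydroxyl of 5 (4-OH), the standard depside condensation; both chelated ortho-hydroxyls stay free after aqueous work-up, and no stereocentre is created.

**Step 4**
Reactants: 6 4-formyl-3-hydroxy-2,5-dimethylphenyl 2-hydroxy-3-iodo-4-methoxy-6-methylbenzoate
Product: 7 2-hydroxy-4-[(2-hydroxy-3-iodo-4-methoxy-6-methylbenzoyl)oxy]-3,6-dimethylbenzoic acid
Conditions: NaClO2 (3 equiv), NaH2PO4 (4 equiv), 2-methyl-2-butene (20 equiv), THF–t-BuOH–H2O, 0 °C to 20 °C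
Reagents that add atoms: sodium chlorite, [Na+].[O-]Cl=O
Why: Pinnick chlorite oxidation converts the aryl aldehyde into the acid at pH 3–4, where the aryl ester, phenols and aryl iodide are inert, and 2-methyl-2-butene removes HOCl so that ring A is not chlorinated; no stereocentre is created.

**Step 5**
Reactants: 7 2-hydroxy-4-[(2-hydroxy-3-iodo-4-methoxy-6-methylbenzoyl)oxy]-3,6-dimethylbenzoic acid; 8 nitromethane
Product: 10 baeomycesic acid, via nitromethyl depside acid 9 (not isolated)
Conditions: 8 (2 equiv), Pd2(dba)3 (5 mol %), XPhos (12 mol %), Cs2CO3 (4.5 equiv), 4 Å MS, 1,4-dioxane, 60 °C; then same flask, 0 °C, THF, aq. TiCl3 (10 equiv)/NH4OAc, pH 5–6, 20 °C; dilute HCl work-up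
Reagents that add atoms: water, O
Why: Zerovalent palladium with XPhos inserts into the C3–I bond and the nitronate of nitromethane is C-arylated (Pd-catalysed nitromethylation of aryl halides), joining two carbons that are both electrophilic by normal polarity; the nitronate of 9 is then reduced by trivalent titanium to the imine, which hydrolyses to the aldehyde (McMurry variant of the Nef reaction), and no stereocentre is created.

**Compound list**
1 | methyl orsellinate (methyl 2,4-dihydroxy-6-methylbenzoate) | COC(=O)c1c(C)cc(O)cc1O | starting material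
2 | methyl 2,4-dihydroxy-3-iodo-6-methylbenzoate | COC(=O)c1c(C)cc(O)c(I)c1O | intermediate
3 | methyl 3-iodoeverninate (methyl 2-hydroxy-3-iodo-4-methoxy-6-methylbenzoate) | COC(=O)c1c(C)cc(OC)c(I)c1O | intermediate (not isolated)
4 | 2-hydroxy-3-iodo-4-methoxy-6-methylbenzoic acid | OC(=O)c1c(C)cc(OC)c(I)c1O | intermediate
5 | 2,4-dihydroxy-3,6-dimethylbenzaldehyde | O=Cc1c(C)cc(O)c(C)c1O | starting material
6 | 4-formyl-3-hydroxy-2,5-dimethylphenyl 2-hydroxy-3-iodo-4-methoxy-6-methylbenzoate | COc1cc(C)c(C(=O)Oc2cc(C)c(C=O)c(O)c2C)c(O)c1I | intermediate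
7 | 2-hydroxy-4-[(2-hydroxy-3-iodo-4-methoxy-6-methylbenzoyl)oxy]-3,6-dimethylbenzoic acid | COc1cc(C)c(C(=O)Oc2cc(C)c(C(=O)O)c(O)c2C)c(O)c1I | intermediate
8 | nitromethane | C[N+](=O)[O-] | starting material
9 | 2-hydroxy-4-{[2-hydroxy-4-methoxy-6-methyl-3-(nitromethyl)benzoyl]oxy}-3,6-dimethylbenzoic acid (present in the flask as its cesium nitronate) | COc1cc(C)c(C(=O)Oc2cc(C)c(C(=O)O)c(O)c2C)c(O)c1C[N+](=O)[O-] | intermediate (not isolated)
10 | baeomycesic acid (4-[(3-formyl-2-hydroxy-4-methoxy-6-methylbenzoyl)oxy]-2-hydroxy-3,6-dimethylbenzoic acid) | COc1cc(C)c(C(=O)Oc2cc(C)c(C(=O)O)c(O)c2C)c(O)c1C=O | target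

**Totals**
Total step count: 5. Longest linear sequence: 5 steps (1 → 2 → 4 → 6 → 7 → 10); 5 and 8 are bought and added in steps 3 and 5.

**Steps most likely to fail, with fallbacks**

The riskiest is step 5. The coupling runs on a hindered, di-ortho-oxygenated aryl iodide that carries a free acid, two phenols and a base-sensitive aryl ester. Protodeiodination, cleavage of the depside by carbonate or nitronate, or a poor Nef reaction in the crude mixture could each defeat it. The fallback sets out from 4 and comes back at 9. Acid 4 is nitromethylated with the same catalyst before the aryl ester exists, giving 2-hydroxy-4-methoxy-6-methyl-3-(nitromethyl)benzoic acid F1. Trifluoroacetic anhydride condensation of F1 with 5 gives 4-formyl-3-hydroxy-2,5-dimethylphenyl 2-hydroxy-4-methoxy-6-methyl-3-(nitromethyl)benzoate F2. Pinnick oxidation of F2 gives 9, which is now isolated and taken to 10 by the buffered TiCl3 Nef reaction as a separate operation.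

Second is step 1. Iodination could also occur at C5 or go on to the 3,5-diiodide. The fallback sets out from 1 and comes back at 3. It places the iodine on the symmetric resorcinol before the carboxyl exists. Ester 1 is saponified and decarboxylated (aq. NaOH, reflux; then HCl, 60 °C) to orcinol F3, which is also a cheap article of commerce. I2/NaHCO3 in water gives 2-iodo-5-methylbenzene-1,3-diol F4. Ortho-carboxylation with MeOMgOCO2Me in DMF at 120 °C can then only reach the two equivalent positions next to the methyl group, and gives 2,4-dihydroxy-3-iodo-6-methylbenzoic acid F5. MeI (2.1 equiv) and K2CO3 in acetone esterify the acid and methylate the 4-OH to give 3, which re-enters at the KOH stage of step 2.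

Third is step 3. Both partners are hindered, and trifluoroacetic acid could cause loss or migration of the iodine on the electron-rich ring. The fallback sets out from 4 and comes back at 6, and replaces acidic anhydride activation by an anionic acyl transfer. Acid 4 with acetone, trifluoroacetic anhydride and trifluoroacetic acid gives 8-iodo-7-methoxy-2,2,5-trimethyl-4H-1,3-benzodioxin-4-one F6. The cesium 4-phenoxide of 5 (Cs2CO3, DMF, 60 °C) opens F6 at the carbonyl with loss of acetone and gives 6 with its ortho-hydroxyl free.

**Further compounds**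
F1 | step 5 | 2-hydroxy-4-methoxy-6-methyl-3-(nitromethyl)benzoic acid | COc1cc(C)c(C(=O)O)c(O)c1C[N+](=O)[O-]
F2 | step 5 | 4-formyl-3-hydroxy-2,5-dimethylphenyl 2-hydroxy-4-methoxy-6-methyl-3-(nitromethyl)benzoate | COc1cc(C)c(C(=O)Oc2cc(C)c(C=O)c(O)c2C)c(O)c1C[N+](=O)[O-]
F3 | step 1 | orcinol (5-methylbenzene-1,3-diol) | Cc1cc(O)cc(O)c1
F4 | step 1 | 2-iodo-5-methylbenzene-1,3-diol | Cc1cc(O)c(I)c(O)c1
F5 | step 1 | 2,4-dihydroxy-3-iodo-6-methylbenzoic acid | Cc1cc(O)c(I)c(O)c1C(=O)O
F6 | step 3 | 8-iodo-7-methoxy-2,2,5-trimethyl-4H-1,3-benzodioxin-4-one | COc1cc(C)c2C(=O)OC(C)(C)Oc2c1I
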